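## Retrosynthetic overview

1. The target comes from global desilylation of its bis-silyl ether, whose C10 carbinol is made by chelate-controlled reduction of a C10 ketone.
2. The C10 ketone is cut at C8–C9: a [3,3] ketal Claisen rearrangement joins a tetrahydrofuran methyl-ketone dimethyl ketal to a racemic 2-(acetoxymethyl)allylic alcohol and fixes the C6=C7 geometry in the same step.
3. The ketal fragment comes from (R)-(−)-linalool: epoxidation and 5-exo ring closure make the only ring (the oxolane) in the first step; the vinyl group then becomes the methyl ketone.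
4. The allylic alcohol fragment comes from geraniol: cleavage of the 6,7-olefin to an aldehyde, addition of a 2-lithioallyl alkoxide, acetylation of the primary hydroxyl.
5. Ring order: the single oxolane ring is formed first and carried unchanged to the end.

Assumption: the target is numbered along its backbone, C1 (CH2OH) to C15 (carbinol carbon of the hydroxyisopropyl group), with the acetoxymethyl carbon on C7 called C7′. The stereocentres are C10 (S), C11 (R) and C14 (S); C2=C3 is E and C6=C7 is Z (C5 trans to C8). (R)-(−)-Linalool of high ee, geraniol and 2-bromoprop-2-en-1-ol are bought.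

## Route

Step 1
Reactants: 1 (R)-(−)-linalool
Product: 3 2-[(2S,5R)-5-ethenyl-5-methyloxolan-2-yl]propan-2-ol (cis-furanoid linalool oxide), via 6R-epoxylinalool 2 (not isolated)
Conditions: mCPBA (1.05 equiv), CH2Cl2, 0 °C; then CSA (5 mol%), rt; careful SiO2 chromatography, cis isomer collected
Reagents that add atoms: 3-chloroperoxybenzoic acid, OOC(=O)c1cccc(Cl)c1
Why: Prilezhaev epoxidation of the electron-rich trisubstituted olefin followed by acid-catalysed 5-exo epoxide opening by the tertiary hydroxyl with inversion at C14; C11 is the bought linalool centre, the peracid shows no useful facial bias (cis:trans about 1:1, some pyranoid isomers), and the cis isomer 3 arising from the 6R epoxide is separated and carried on.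

Step 2
Reactants: 3 2-[(2S,5R)-5-ethenyl-5-methyloxolan-2-yl]propan-2-ol
Product: 4 triethyl({2-[(2S,5R)-5-ethenyl-5-methyloxolan-2-yl]propan-2-yl}oxy)silane
Conditions: Et3SiOTf, 2,6-lutidine, CH2Cl2, −78 to 0 °C
Reagents that add atoms: triethylsilyl trifluoromethanesulfonate, CC[Si](CC)(CC)OS(=O)(=O)C(F)(F)F
Why: silyl triflate silylation of the hindered tertiary alcohol, needed because a free cis C15 hydroxyl would trap the later ketone and ketal as a bicyclic ketal and stop the Claisen step.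

Step 3
Reactants: 4 triethyl({2-[(2S,5R)-5-ethenyl-5-methyloxolan-2-yl]propan-2-yl}oxy)silane
Product: 5 1-[(2R,5S)-2-methyl-5-{2-[(triethylsilyl)oxy]propan-2-yl}oxolan-2-yl]ethan-1-one
Conditions: PdCl2(quinox) (5 mol%; quinox = 2-(4,5-dihydro-1,3-oxazol-2-yl)quinoline), AgSbF6 (12 mol%), t-BuOOH (70% aq, 12 equiv), CH2Cl2, 0 °C to rt
Reagents that add atoms: tert-butyl hydroperoxide, CC(C)(C)OO
Why: peroxide-mediated Tsuji–Wacker oxidation, in which the quinoline–oxazoline ligand enforces Markovnikov oxygen delivery even next to an ether oxygen, converts the vinyl group into the methyl ketone without touching the quaternary C11 or C14.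

Step 4
Reactants: 5 1-[(2R,5S)-2-methyl-5-{2-[(triethylsilyl)oxy]propan-2-yl}oxolan-2-yl]ethan-1-one
Product: 6 (2R,5S)-2-(1,1-dimethoxyethyl)-2-methyl-5-{2-[(triethylsilyl)oxy]propan-2-yl}oxolane
Conditions: MeOSiMe3 (2.5 equiv), Me3SiOTf (5 mol%), CH2Cl2, −78 to −20 °C; pyridine quench
Reagents that add atoms: methoxytrimethylsilane, CO[Si](C)(C)C
Why: Noyori ketalisation under aprotic conditions gives the dimethyl ketal of the hindered ketone while the tertiary silyl ether survives.

Step 5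
Reactants: 7 geraniol
Product: 8 tert-butyl{[(2E)-3,7-dimethylocta-2,6-dien-1-yl]oxy}diphenylsilane
Conditions: t-BuPh2SiCl, imidazole, DMF, rt
Reagents that add atoms: tert-butyl(chloro)diphenylsilane, CC(C)(C)[Si](Cl)(c1ccccc1)c1ccccc1
Why: standard silylation of the primary allylic alcohol with a group that withstands periodic acid, organolithium and hot weak acid and is removed by fluoride at the end.

Step 6
Reactants: 8 tert-butyl{[(2E)-3,7-dimethylocta-2,6-dien-1-yl]oxy}diphenylsilane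
Product: 9 tert-butyl{[(2E)-5-(3,3-dimethyloxiran-2-yl)-3-methylpent-2-en-1-yl]oxy}diphenylsilane (racemic)
Conditions: mCPBA (1.0 equiv), NaHCO3, CH2Cl2, −20 to 0 °C
Reagents that add atoms: 3-chloroperoxybenzoic acid, OOC(=O)c1cccc(Cl)c1
Why: Prilezhaev epoxidation picks the remote 6,7-olefin because the 2,3-olefin is deactivated by the allylic silyloxy group; the new centre is racemic and is destroyed in the next step.

Step 7
Reactants: 9 tert-butyl{[(2E)-5-(3,3-dimethyloxiran-2-yl)-3-methylpent-2-en-1-yl]oxy}diphenylsilane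
Product: 10 (4E)-6-[(tert-butyldiphenylsilyl)oxy]-4-methylhex-4-enal
Conditions: H5IO6 (1.2 equiv), THF/Et2O, 0 °C
Reagents that add atoms: none
Why: periodic acid opens the epoxide to the glycol and cleaves it (Malaprade glycol cleavage) to the aldehyde and acetone without touching the trisubstituted E-olefin.

Step 8
Reactants: 10 (4E)-6-[(tert-butyldiphenylsilyl)oxy]-4-methylhex-4-enal
Product: 11 (6E)-8-[(tert-butyldiphenylsilyl)oxy]-6-methyl-2-methylideneoct-6-ene-1,3-diol (racemic)
Conditions: 2-bromoprop-2-en-1-ol, t-BuLi (3.1 equiv), Et2O, −78 to 0 °C; then 10, −78 °C; aq NH4Cl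
Reagents that add atoms: 2-bromoprop-2-en-1-ol, OCC(Br)=C
Why: bromine–lithium exchange gives the O,2-dilithio allyl alcohol, whose vinyllithium adds 1,2 to the aldehyde to deliver the 2-methylene-1,3-diol in one operation; the carbinol centre is racemic and is removed in step 10.

Step 9
Reactants: 11 (6E)-8-[(tert-butyldiphenylsilyl)oxy]-6-methyl-2-methylideneoct-6-ene-1,3-diol
Product: 12 (6E)-8-[(tert-butyldiphenylsilyl)oxy]-3-hydroxy-6-methyl-2-methylideneoct-6-en-1-yl acetate (racemic)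
Conditions: AcCl (1.05 equiv), 2,4,6-collidine, CH2Cl2, −78 °C
Reagents that add atoms: acetyl chloride, CC(Cl)=O
Why: kinetically selective acylation of the primary over the secondary allylic hydroxyl with acetyl chloride and a hindered pyridine base installs the final C7′ acetate.

Step 10
Reactants: 6 (2R,5S)-2-(1,1-dimethoxyethyl)-2-methyl-5-{2-[(triethylsilyl)oxy]propan-2-yl}oxolane; 12 (6E)-8-[(tert-butyldiphenylsilyl)oxy]-3-hydroxy-6-methyl-2-methylideneoct-6-en-1-yl acetate
Product: 15 (2Z,6E)-8-[(tert-butyldiphenylsilyl)oxy]-6-methyl-2-{3-[(2R,5S)-2-methyl-5-{2-[(triethylsilyl)oxy]propan-2-yl}oxolan-2-yl]-3-oxopropyl}octa-2,6-dien-1-yl acetate, via mixed methyl allyl ketal 13 (not isolated), via allyl vinyl ether 14 (not isolated)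
Conditions: 6 (2 equiv), EtCO2H (10 mol%), xylene, 135 °C, MeOH distilled off, 12–24 h
Reagents that add atoms: none
Why: ketal Claisen rearrangement ([3,3]-sigmatropic, Johnson type): alcohol exchange and loss of methanol can only give the enol ether toward the methyl group because C11 is quaternary, and the chair transition state with the C5 chain equatorial forms the C8–C9 bond with C5 trans to C8 (the Z acetoxymethyl olefin); the carbinol centre of racemic 12 becomes sp2, so a single product results.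

Step 11
Reactants: 15 (2Z,6E)-8-[(tert-butyldiphenylsilyl)oxy]-6-methyl-2-{3-[(2R,5S)-2-methyl-5-{2-[(triethylsilyl)oxy]propan-2-yl}oxolan-2-yl]-3-oxopropyl}octa-2,6-dien-1-yl acetate
Product: 16 (2Z,6E)-8-[(tert-butyldiphenylsilyl)oxy]-2-{(3S)-3-hydroxy-3-[(2R,5S)-2-methyl-5-{2-[(triethylsilyl)oxy]propan-2-yl}oxolan-2-yl]propyl}-6-methylocta-2,6-dien-1-yl acetate
Conditions: Zn(BH4)2 (1.5 equiv), Et2O, −30 to 0 °C
Reagents that add atoms: none
Why: Cram chelate-controlled reduction: zinc bridges the C10 carbonyl and the ring oxygen, and hydride is expected to enter from the face of the C11 methyl group, anti to ring C12, setting 10S from the bought 11R centre (untested on this substrate); the acetate and silyl ethers are inert to zinc borohydride.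

Step 12
Reactants: 16 (2Z,6E)-8-[(tert-butyldiphenylsilyl)oxy]-2-{(3S)-3-hydroxy-3-[(2R,5S)-2-methyl-5-{2-[(triethylsilyl)oxy]propan-2-yl}oxolan-2-yl]propyl}-6-methylocta-2,6-dien-1-yl acetate
Product: 17 (2Z,6E)-8-hydroxy-2-{(3S)-3-hydroxy-3-[(2R,5S)-5-(2-hydroxypropan-2-yl)-2-methyloxolan-2-yl]propyl}-6-methylocta-2,6-dien-1-yl acetate (CNP0272745.3)
Conditions: Bu4NF (4 equiv), AcOH (4 equiv), THF, 0 °C to rt
Reagents that add atoms: none
Why: buffered fluoride desilylation removes the primary allylic and the tertiary silyl ether in one operation without cleaving or moving the allylic acetate and without touching any stereocentre.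

## Compound list

1 | (R)-(−)-linalool, (3R)-3,7-dimethylocta-1,6-dien-3-ol | C=C[C@](C)(O)CCC=C(C)C | starting material
2 | (3R)-5-[(2R)-3,3-dimethyloxiran-2-yl]-3-methylpent-1-en-3-ol (6R epoxide of linalool, formed beside its 6S epimer) | C=C[C@](C)(O)CC[C@H]1OC1(C)C | intermediate
3 | 2-[(2S,5R)-5-ethenyl-5-methyloxolan-2-yl]propan-2-ol (cis-furanoid linalool oxide) | C=C[C@@]1(C)CC[C@@H](C(C)(C)O)O1 | intermediate
4 | triethyl({2-[(2S,5R)-5-ethenyl-5-methyloxolan-2-yl]propan-2-yl}oxy)silane | C=C[C@@]1(C)CC[C@@H](C(C)(C)O[Si](CC)(CC)CC)O1 | intermediate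
5 | 1-[(2R,5S)-2-methyl-5-{2-[(triethylsilyl)oxy]propan-2-yl}oxolan-2-yl]ethan-1-one | CC(=O)[C@@]1(C)CC[C@@H](C(C)(C)O[Si](CC)(CC)CC)O1 | intermediate
6 | (2R,5S)-2-(1,1-dimethoxyethyl)-2-methyl-5-{2-[(triethylsilyl)oxy]propan-2-yl}oxolane | CC(OC)(OC)[C@@]1(C)CC[C@@H](C(C)(C)O[Si](CC)(CC)CC)O1 | intermediate
7 | geraniol, (2E)-3,7-dimethylocta-2,6-dien-1-ol | CC(C)=CCC/C(C)=C/CO | starting material
8 | tert-butyl{[(2E)-3,7-dimethylocta-2,6-dien-1-yl]oxy}diphenylsilane | CC(C)=CCC/C(C)=C/CO[Si](c1ccccc1)(c1ccccc1)C(C)(C)C | intermediate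
9 | tert-butyl{[(2E)-5-(3,3-dimethyloxiran-2-yl)-3-methylpent-2-en-1-yl]oxy}diphenylsilane (racemic) | CC1(C)OC1CC/C(C)=C/CO[Si](c1ccccc1)(c1ccccc1)C(C)(C)C | intermediate
10 | (4E)-6-[(tert-butyldiphenylsilyl)oxy]-4-methylhex-4-enal | O=CCC/C(C)=C/CO[Si](c1ccccc1)(c1ccccc1)C(C)(C)C | intermediate
11 | (6E)-8-[(tert-butyldiphenylsilyl)oxy]-6-methyl-2-methylideneoct-6-ene-1,3-diol (racemic) | OCC(=C)C(O)CC/C(C)=C/CO[Si](c1ccccc1)(c1ccccc1)C(C)(C)C | intermediate
12 | (6E)-8-[(tert-butyldiphenylsilyl)oxy]-3-hydroxy-6-methyl-2-methylideneoct-6-en-1-yl acetate (racemic) | CC(=O)OCC(=C)C(O)CC/C(C)=C/CO[Si](c1ccccc1)(c1ccccc1)C(C)(C)C | intermediate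
13 | (6E)-8-[(tert-butyldiphenylsilyl)oxy]-3-({1-methoxy-1-[(2R,5S)-2-methyl-5-{2-[(triethylsilyl)oxy]propan-2-yl}oxolan-2-yl]ethyl}oxy)-6-methyl-2-methylideneoct-6-en-1-yl acetate (mixed ketal, diastereomer mixture) | CC(OC)(OC(CC/C(C)=C/CO[Si](c1ccccc1)(c1ccccc1)C(C)(C)C)C(=C)COC(C)=O)[C@@]1(C)CC[C@@H](C(C)(C)O[Si](CC)(CC)CC)O1 | intermediate
14 | (6E)-8-[(tert-butyldiphenylsilyl)oxy]-6-methyl-2-methylidene-3-({1-[(2R,5S)-2-methyl-5-{2-[(triethylsilyl)oxy]propan-2-yl}oxolan-2-yl]ethenyl}oxy)oct-6-en-1-yl acetate (allyl vinyl ether, epimer mixture at the allylic carbon) | C=C(OC(CC/C(C)=C/CO[Si](c1ccccc1)(c1ccccc1)C(C)(C)C)C(=C)COC(C)=O)[C@@]1(C)CC[C@@H](C(C)(C)O[Si](CC)(CC)CC)O1 | intermediate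
15 | (2Z,6E)-8-[(tert-butyldiphenylsilyl)oxy]-6-methyl-2-{3-[(2R,5S)-2-methyl-5-{2-[(triethylsilyl)oxy]propan-2-yl}oxolan-2-yl]-3-oxopropyl}octa-2,6-dien-1-yl acetate | CC(=O)OC/C(=C\CC/C(C)=C/CO[Si](c1ccccc1)(c1ccccc1)C(C)(C)C)CCC(=O)[C@@]1(C)CC[C@@H](C(C)(C)O[Si](CC)(CC)CC)O1 | intermediate
16 | (2Z,6E)-8-[(tert-butyldiphenylsilyl)oxy]-2-{(3S)-3-hydroxy-3-[(2R,5S)-2-methyl-5-{2-[(triethylsilyl)oxy]propan-2-yl}oxolan-2-yl]propyl}-6-methylocta-2,6-dien-1-yl acetate | CC(=O)OC/C(=C\CC/C(C)=C/CO[Si](c1ccccc1)(c1ccccc1)C(C)(C)C)CC[C@H](O)[C@@]1(C)CC[C@@H](C(C)(C)O[Si](CC)(CC)CC)O1 | intermediate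
17 | (2Z,6E)-8-hydroxy-2-{(3S)-3-hydroxy-3-[(2R,5S)-5-(2-hydroxypropan-2-yl)-2-methyloxolan-2-yl]propyl}-6-methylocta-2,6-dien-1-yl acetate | CC(=O)OC/C(=C\CC/C(C)=C/CO)CC[C@H](O)[C@@]1(C)CC[C@@H](C(C)(C)O)O1 | target

## Step count and risks

Total steps: 12 (steps 1–4 for the oxolane fragment, steps 5–9 for the chain fragment, steps 10–12 after joining).
Longest linear sequence: 8 steps (geraniol 7 to target 17, steps 5–12).

Most likely to fail:

Step 3, the Wacker oxidation. The vinyl group sits on a fully substituted, oxygen-bearing carbon, so turnover may be slow or some aldehyde may form. The fallback sets out from 4 and comes back at 5. Ozonolysis of 4 (O3, CH2Cl2/MeOH, −78 °C; Me2S) gives (2R,5S)-2-methyl-5-{2-[(triethylsilyl)oxy]propan-2-yl}oxolane-2-carbaldehyde F1. Addition of MeMgBr (Et2O, −78 °C) gives 1-[(2R,5S)-2-methyl-5-{2-[(triethylsilyl)oxy]propan-2-yl}oxolan-2-yl]ethan-1-ol F2 as an epimer mixture that does not matter. Dess–Martin periodinane (CH2Cl2, NaHCO3) oxidises it to 5.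

Step 10, the ketal Claisen coupling. Exchange of a hindered ketal with a secondary allylic alcohol may be incomplete, and hot acid could loosen the tertiary silyl ether or move the acetate. The fallback sets out from 12 (with 5) and comes back at 15 by a Carroll rearrangement, which needs no acid. Alcohol 12 with 1,1′-carbonyldiimidazole (CH2Cl2, rt) gives (6E)-2-[(acetyloxy)methyl]-8-[(tert-butyldiphenylsilyl)oxy]-6-methylocta-1,6-dien-3-yl 1H-imidazole-1-carboxylate F3. The lithium enolate of 5 (LDA, THF, −78 °C) is C-acylated by it in the presence of BF3·OEt2 to give the allylic β-keto ester (6E)-2-[(acetyloxy)methyl]-8-[(tert-butyldiphenylsilyl)oxy]-6-methylocta-1,6-dien-3-yl 3-[(2R,5S)-2-methyl-5-{2-[(triethylsilyl)oxy]propan-2-yl}oxolan-2-yl]-3-oxopropanoate F4. Heating in xylene (140 °C) brings about the [3,3] shift through the same chair and loss of CO2, giving 15.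

Step 11, the C10 reduction. The bulky silyloxy group next to the ring oxygen may weaken chelation and lower the diastereomer ratio. The fallback sets out from 15 and comes back at 17, with the order of the last two operations reversed. Desilylation of 15 (Bu4NF, AcOH, THF) gives the keto diol (2Z,6E)-8-hydroxy-2-{3-[(2R,5S)-5-(2-hydroxypropan-2-yl)-2-methyloxolan-2-yl]-3-oxopropyl}-6-methylocta-2,6-dien-1-yl acetate F5. Reduction with Zn(BH4)2 (Et2O/THF, −30 °C) then gives 17 directly. The free C15 hydroxyl becomes a zinc alkoxide that binds the ring oxygen and the carbonyl oxygen together, locking the carbonyl syn to the ring oxygen and further shielding the C12 face.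

Further compounds
F1 | step 3 | (2R,5S)-2-methyl-5-{2-[(triethylsilyl)oxy]propan-2-yl}oxolane-2-carbaldehyde | O=C[C@@]1(C)CC[C@@H](C(C)(C)O[Si](CC)(CC)CC)O1
F2 | step 3 | 1-[(2R,5S)-2-methyl-5-{2-[(triethylsilyl)oxy]propan-2-yl}oxolan-2-yl]ethan-1-ol (carbinol epimer mixture) | CC(O)[C@@]1(C)CC[C@@H](C(C)(C)O[Si](CC)(CC)CC)O1
F3 | step 10 | (6E)-2-[(acetyloxy)methyl]-8-[(tert-butyldiphenylsilyl)oxy]-6-methylocta-1,6-dien-3-yl 1H-imidazole-1-carboxylate (racemic) | CC(=O)OCC(=C)C(CC/C(C)=C/CO[Si](c1ccccc1)(c1ccccc1)C(C)(C)C)OC(=O)n1ccnc1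
F4 | step 10 | (6E)-2-[(acetyloxy)methyl]-8-[(tert-butyldiphenylsilyl)oxy]-6-methylocta-1,6-dien-3-yl 3-[(2R,5S)-2-methyl-5-{2-[(triethylsilyl)oxy]propan-2-yl}oxolan-2-yl]-3-oxopropanoate (epimer mixture at the allylic carbon) | CC(=O)OCC(=C)C(CC/C(C)=C/CO[Si](c1ccccc1)(c1ccccc1)C(C)(C)C)OC(=O)CC(=O)[C@@]1(C)CC[C@@H](C(C)(C)O[Si](CC)(CC)CC)O1
F5 | step 11 | (2Z,6E)-8-hydroxy-2-{3-[(2R,5S)-5-(2-hydroxypropan-2-yl)-2-methyloxolan-2-yl]-3-oxopropyl}-6-methylocta-2,6-dien-1-yl acetate | CC(=O)OC/C(=C\CC/C(C)=C/CO)CCC(=O)[C@@]1(C)CC[C@@H](C(C)(C)O)O1
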